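**Remarks on the chemistry (assumptions)**
- The SMILES is read as (2R,3S,4S)-robinetinidol (2,3-trans, 3,4-trans) joined through C4 to C8 of (2R,3S)-catechin.
- The sense of induction of Rh2(R-PTTL)4 on diazo ester 5 is taken to give the (2S) series; if the opposite sense is found, Rh2(S-PTTL)4 is used without other change.

**Retrosynthetic overview**
1. Target ⇐ fluoride desilylation and hydrogenolysis of nine benzyl ethers from a fully protected bis-flavan.
2. Protected bis-flavan ⇐ one-carbon ring enlargement of the furan ring of a trans-2-aryl-2,3-dihydrobenzofuran-3-carbaldehyde: C2 shifts from C3 to the silyl-activated formyl carbon, and the resulting 3-silyloxyflavan-4-yl cation is captured by C8 of penta-O-benzylcatechin. This one operation gives the upper pyran ring (O1–C2–C3–C4–C4a–C8a), the C4–C8 bond and the C3 and C4 stereocentres.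
3. Enabling feature: C4 is benzylic to ring A, para to O7 and ortho to O1 (a 2,4-dioxygenated benzyl cation), and the migrating C2 carries O1 and the electron-rich ring B.
4. Aldehyde ⇐ enantioselective dirhodium-carbene 1,5 C–H insertion of an aryldiazoacetate (sets C2), then reduction, oxidation and epimerisation; diazo ester ⇐ diazoacetate homologation of a 2,4-dialkoxybenzaldehyde made by Mitsunobu etherification.
5. Ring order: rings A and B are bought; dihydrofuran ring (step 4) → upper pyran ring by ring enlargement (step 9); the lower flavan unit comes intact from (+)-catechin.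

Key step: step 9

**Route**

Step 1
Reactants: 1 4-(benzyloxy)-2-hydroxybenzaldehyde; 2 3,4,5-tris(benzyloxy)benzyl alcohol
Product: 3 4-(benzyloxy)-2-{[3,4,5-tris(benzyloxy)phenyl]methoxy}benzaldehyde
Conditions: PPh3, DIAD, THF, 0 °C → rt
Reagents that add atoms: none
Why: Mitsunobu etherification of the acidic salicylaldehyde-type phenol with the primary benzylic alcohol proceeds under neutral conditions that leave the aldehyde and benzyl ethers untouched; no stereocentre is formed.

Step 2
Reactants: 3 4-(benzyloxy)-2-{[3,4,5-tris(benzyloxy)phenyl]methoxy}benzaldehyde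
Product: 4 ethyl (Z)-2-[4-(benzyloxy)-2-{[3,4,5-tris(benzyloxy)phenyl]methoxy}phenyl]-3-hydroxyprop-2-enoate (enol form of the α-formyl arylacetate)
Conditions: N2CHCO2Et (1.2 equiv), HBF4·OEt2 (10 mol%), CH2Cl2, −78 °C
Reagents that add atoms: ethyl diazoacetate, [N-]=[N+]=CC(=O)OCC
Why: Roskamp-type homologation in its aryl-shift mode: the acid-activated aldehyde adds the diazo ester and the electron-rich 2,4-dialkoxyphenyl group migrates with loss of N2, giving the α-formyl ester as its hydrogen-bonded enol; no lasting stereocentre is formed.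

Step 3
Reactants: 4 ethyl (Z)-2-aryl-3-hydroxyprop-2-enoate
Product: 5 ethyl 2-[4-(benzyloxy)-2-{[3,4,5-tris(benzyloxy)phenyl]methoxy}phenyl]-2-diazoacetate
Conditions: p-ABSA, Et3N, MeCN, 0 °C → rt
Reagents that add atoms: 4-acetamidobenzenesulfonyl azide (p-ABSA), CC(=O)Nc1ccc(cc1)S(=O)(=O)N=[N+]=[N-]
Why: Regitz deformylative diazo transfer: the formyl-activated carbon attacks the sulfonyl azide and the formyl group leaves as the N-formylsulfonamide, giving the donor/acceptor diazo ester under mild base that all ethers tolerate.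

Step 4
Reactants: 5 ethyl 2-aryl-2-diazoacetate
Product: 6 ethyl (2S,3R)-6-(benzyloxy)-2-[3,4,5-tris(benzyloxy)phenyl]-2,3-dihydro-1-benzofuran-3-carboxylate (2,3-cis)
Conditions: Rh2(R-PTTL)4 (dirhodium tetrakis[N-phthaloyl-(R)-tert-leucinate], 1 mol%), toluene, −60 °C
Reagents that add atoms: none
Why: Enantioselective intramolecular 1,5 C–H insertion of the dirhodium donor/acceptor carbene into the ether-activated benzylic C–H bond, closely precedented for 2-(benzyloxy)phenyl diazoacetates, closes the dihydrofuran ring; the chiral carboxylate ligands set C2 and the concerted insertion gives the cis ester.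

Step 5
Reactants: 6 ethyl (2S,3R)-cis-dihydrobenzofuran-3-carboxylate
Product: 7 [(2S,3S)-6-(benzyloxy)-2-[3,4,5-tris(benzyloxy)phenyl]-2,3-dihydro-1-benzofuran-3-yl]methanol (2,3-cis)
Conditions: LiAlH4, THF, 0 °C
Reagents that add atoms: none
Why: Hydride reduction of the ester to the primary alcohol leaves benzyl ethers and both stereocentres alone; the C3 descriptor changes only because the substituent priorities change.

Step 6
Reactants: 7 (2S,3S)-cis-3-(hydroxymethyl)dihydrobenzofuran
Product: 9 (2S,3S)-6-(benzyloxy)-2-[3,4,5-tris(benzyloxy)phenyl]-2,3-dihydro-1-benzofuran-3-carbaldehyde (2,3-trans), via cis-aldehyde 8 (not isolated)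
Conditions: Dess–Martin periodinane, CH2Cl2, 0 °C → rt; work-up; then DBU (0.2 equiv), CH2Cl2, rt
Reagents that add atoms: none
Why: Dess–Martin oxidation gives the cis α-aryl aldehyde, which DBU-mediated enolisation equilibrates to the more stable 2,3-trans isomer (C3 under thermodynamic control); C2 is safe because ring opening by β-elimination would be the reverse of a disfavoured 5-endo-trig closure.

Step 7
Reactants: 10 (+)-catechin
Product: 11 5,7,3',4'-tetra-O-benzyl-(+)-catechin
Conditions: BnBr (4.4 equiv), K2CO3, DMF, 0 °C → rt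
Reagents that add atoms: benzyl bromide, BrCc1ccccc1
Why: Williamson etherification with a weak base alkylates the four phenols selectively and leaves the secondary 3-OH and both stereocentres untouched.

Step 8
Reactants: 11 5,7,3',4'-tetra-O-benzyl-(+)-catechin
Product: 12 3,5,7,3',4'-penta-O-benzyl-(+)-catechin
Conditions: NaH, BnBr, DMF, 0 °C → rt
Reagents that add atoms: benzyl bromide, BrCc1ccccc1
Why: Williamson etherification of the secondary alkoxide blocks O3 so that O-silylation or O-alkylation of the nucleophile cannot compete in the key step; C2 and C3 are unaffected.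

Step 9
Reactants: 9 (2S,3S)-trans-2-aryl-2,3-dihydrobenzofuran-3-carbaldehyde; 12 3,5,7,3',4'-penta-O-benzyl-(+)-catechin (2.5 equiv)
Product: 14 3-O-triethylsilyl-nona-O-benzyl-robinetinidol-(4α→8)-catechin [(2R,3S,4S) upper unit with 7,3',4',5'-OBn and 3-OSiEt3; (2R,3S) lower unit with 3,5,7,3',4'-OBn], via flavan-4-yl cation 13 (not isolated)
Conditions: Et3SiOTf (1.5 equiv), 2,6-di-tert-butyl-4-methylpyridine (2 equiv), 4 Å MS, CH2Cl2, −78 → −40 °C
Reagents that add atoms: triethylsilyl trifluoromethanesulfonate, CC[Si](CC)(CC)OS(=O)(=O)C(F)(F)F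
Why: Proposed new method: O-silylation of the formyl group gives a silyloxycarbenium ion to which C2 (the best donor σ-bond, carrying O1 and the trialkoxyphenyl ring) shifts from the ring carbon with retention, inserting the formyl carbon into the five-membered ring and leaving a 3-silyloxyflavan-4-yl cation stabilised by O7 (para) and O1 (ortho), which C8 of 12 captures in a Friedel–Crafts step. The closest known reaction types are the first stage of the acid-mediated aldehyde–ketone (Danilov) rearrangement, the reverse sense of the semipinacol ring contraction of 4-activated flavan-3-ols to 2-aryl-2,3-dihydrobenzofuran-3-carbaldehydes, and the silyl-triflate-mediated C4–C8 coupling of flavan-4-yl cations with benzylated catechin. The pyran ring is not closed by cyclisation but arises by a 1,2-alkyl shift (ring enlargement from five to six); the second bond is an intermolecular arylation. C2 keeps its configuration; C3 is set by the formyl face that C2 attacks, expected to place OSiEt3 trans to the 2-aryl group (oxygen over the ring-carbon–aryl bond, formyl hydrogen eclipsing C–H), with reversibility of the shift funnelling material through the more stable 2,3-trans cation; C4 is set by arene attack anti to OSiEt3 (3,4-trans, 4α). The step needs carbon migration to outrun hydride migration and direct arylation of the carbonyl, which the cation-stabilising groups on C2, the hindered α-branched aldehyde, the far larger population of the stabilised flavanyl cation and the low temperature should secure. It also needs C8 over C6 attack, which the 5,7-di-O-benzyl pattern of 12 is known to favour.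

Step 10
Reactants: 14 3-O-triethylsilyl-nona-O-benzyl-robinetinidol-(4α→8)-catechin
Product: 15 nona-O-benzyl-robinetinidol-(4α→8)-catechin (upper 3-OH free)
Conditions: HF·pyridine, THF/pyridine, 0 °C → rt
Reagents that add atoms: none
Why: Fluoride cleavage of the silyl ether (driven by the Si–F bond) under buffered conditions frees the upper 3-OH without touching benzyl ethers, the interflavan bond or any stereocentre.

Step 11
Reactants: 15 nona-O-benzyl-robinetinidol-(4α→8)-catechin
Product: 16 robinetinidol-(4α→8)-catechin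
Conditions: H2 (1 atm), Pd(OH)2/C, THF/MeOH/H2O, rt; filtration and lyophilisation under argon
Reagents that add atoms: none
Why: Catalytic hydrogenolysis cleaves all nine benzyl ethers (eight aryl, one alkyl) under neutral conditions in which the cyclic C2–O1 bonds and the 5-deoxy interflavan bond are expected to survive, as in procyanidin syntheses, with all five stereocentres untouched.

**Compound list**

1 | 4-(benzyloxy)-2-hydroxybenzaldehyde | O=Cc1ccc(OCc2ccccc2)cc1O | starting material
2 | 3,4,5-tris(benzyloxy)benzyl alcohol | OCc1cc(OCc2ccccc2)c(OCc2ccccc2)c(OCc2ccccc2)c1 | starting material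
3 | 4-(benzyloxy)-2-{[3,4,5-tris(benzyloxy)phenyl]methoxy}benzaldehyde | O=Cc1ccc(OCc2ccccc2)cc1OCc1cc(OCc2ccccc2)c(OCc2ccccc2)c(OCc2ccccc2)c1 | intermediate
4 | ethyl (Z)-2-[4-(benzyloxy)-2-{[3,4,5-tris(benzyloxy)phenyl]methoxy}phenyl]-3-hydroxyprop-2-enoate | CCOC(=O)/C(=C\O)c1ccc(OCc2ccccc2)cc1OCc1cc(OCc2ccccc2)c(OCc2ccccc2)c(OCc2ccccc2)c1 | intermediate
5 | ethyl 2-[4-(benzyloxy)-2-{[3,4,5-tris(benzyloxy)phenyl]methoxy}phenyl]-2-diazoacetate | CCOC(=O)C(=[N+]=[N-])c1ccc(OCc2ccccc2)cc1OCc1cc(OCc2ccccc2)c(OCc2ccccc2)c(OCc2ccccc2)c1 | intermediate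
6 | ethyl (2S,3R)-6-(benzyloxy)-2-[3,4,5-tris(benzyloxy)phenyl]-2,3-dihydro-1-benzofuran-3-carboxylate (cis) | c1ccc(cc1)COc1ccc2c(c1)O[C@H](c1cc(OCc3ccccc3)c(OCc3ccccc3)c(OCc3ccccc3)c1)[C@@H]2C(=O)OCC | intermediate
7 | [(2S,3S)-6-(benzyloxy)-2-[3,4,5-tris(benzyloxy)phenyl]-2,3-dihydro-1-benzofuran-3-yl]methanol (cis) | c1ccc(cc1)COc1ccc2c(c1)O[C@H](c1cc(OCc3ccccc3)c(OCc3ccccc3)c(OCc3ccccc3)c1)[C@@H]2CO | intermediate
8 | (2S,3R)-6-(benzyloxy)-2-[3,4,5-tris(benzyloxy)phenyl]-2,3-dihydro-1-benzofuran-3-carbaldehyde (cis) | c1ccc(cc1)COc1ccc2c(c1)O[C@H](c1cc(OCc3ccccc3)c(OCc3ccccc3)c(OCc3ccccc3)c1)[C@@H]2C=O | intermediate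
9 | (2S,3S)-6-(benzyloxy)-2-[3,4,5-tris(benzyloxy)phenyl]-2,3-dihydro-1-benzofuran-3-carbaldehyde (trans) | c1ccc(cc1)COc1ccc2c(c1)O[C@H](c1cc(OCc3ccccc3)c(OCc3ccccc3)c(OCc3ccccc3)c1)[C@H]2C=O | intermediate
10 | (+)-catechin, (2R,3S) | Oc1cc(O)c2c(c1)O[C@H](c1ccc(O)c(O)c1)[C@@H](O)C2 | starting material
11 | 5,7,3',4'-tetra-O-benzyl-(+)-catechin | c1ccc(cc1)COc1cc(OCc3ccccc3)c2c(c1)O[C@H](c1ccc(OCc3ccccc3)c(OCc3ccccc3)c1)[C@@H](O)C2 | intermediate
12 | 3,5,7,3',4'-penta-O-benzyl-(+)-catechin | c1ccc(cc1)COc1cc(OCc3ccccc3)c2c(c1)O[C@H](c1ccc(OCc3ccccc3)c(OCc3ccccc3)c1)[C@@H](OCc3ccccc3)C2 | intermediate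
13 | (2R,3S)-7-(benzyloxy)-3-(triethylsilyloxy)-2-[3,4,5-tris(benzyloxy)phenyl]chroman-4-ylium (flavan-4-yl cation) | c1ccc(cc1)COc1ccc2c(c1)O[C@H](c1cc(OCc3ccccc3)c(OCc3ccccc3)c(OCc3ccccc3)c1)[C@@H](O[Si](CC)(CC)CC)[CH+]2 | intermediate
14 | 3-O-triethylsilyl-nona-O-benzyl-robinetinidol-(4α→8)-catechin, (2R,3S,4S)/(2R,3S) | c1ccc(cc1)COc1ccc2c(c1)O[C@H](c1cc(OCc3ccccc3)c(OCc3ccccc3)c(OCc3ccccc3)c1)[C@@H](O[Si](CC)(CC)CC)[C@@H]2c1c(OCc3ccccc3)cc(OCc3ccccc3)c2c1O[C@H](c1ccc(OCc3ccccc3)c(OCc3ccccc3)c1)[C@@H](OCc3ccccc3)C2 | intermediate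
15 | nona-O-benzyl-robinetinidol-(4α→8)-catechin (upper 3-OH free) | c1ccc(cc1)COc1ccc2c(c1)O[C@H](c1cc(OCc3ccccc3)c(OCc3ccccc3)c(OCc3ccccc3)c1)[C@@H](O)[C@@H]2c1c(OCc3ccccc3)cc(OCc3ccccc3)c2c1O[C@H](c1ccc(OCc3ccccc3)c(OCc3ccccc3)c1)[C@@H](OCc3ccccc3)C2 | intermediate
16 | robinetinidol-(4α→8)-catechin | Oc1ccc2c(c1)O[C@H](c1cc(O)c(O)c(O)c1)[C@@H](O)[C@@H]2c1c(O)cc(O)c2c1O[C@H](c1ccc(O)c(O)c1)[C@@H](O)C2 | target

**Step count and risks**

Total steps: 11. Longest linear sequence: 9 (steps 1–6, then 9–11); steps 7–8 form the second branch.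

Steps most likely to fail:

1. Step 9 (proposed new method). Hydride instead of carbon may migrate to the activated formyl carbon, followed by proton loss and aromatisation to a benzofuran. The arene may attack the activated carbonyl directly. Facial control at C3 may be poor. Reversible heterolysis of the C2–C3 bond may erode enantiopurity. The fallback uses only known flavan-3,4-diol chemistry and sets out from 12. Commercial (2R,3R)-dihydrorobinetin F1 is benzylated at its four phenols (BnBr, K2CO3, DMF) to (2R,3R)-7-(benzyloxy)-3-hydroxy-2-[3,4,5-tris(benzyloxy)phenyl]chroman-4-one F2. NaBH4 in THF/EtOH reduces the ketone to (2R,3S,4R)-7-(benzyloxy)-2-[3,4,5-tris(benzyloxy)phenyl]chromane-3,4-diol F3. The diol is ionised at C4 with BF3·OEt2 in CH2Cl2/THF at low temperature in the presence of excess 12, the established Lewis-acid condensation of a flavan-3,4-diol with a flavan-3-ol nucleophile, with attack anti to the 3-OH. This comes back to the route at 15.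

2. Step 4. Enantio- or cis/trans control in the carbene insertion may be insufficient, or the carbene may dimerise. The fallback replaces catalyst control by resolution and sets out from 5. Insertion with achiral Rh2(OAc)4 in CH2Cl2 gives racemic cis ethyl 6-(benzyloxy)-2-[3,4,5-tris(benzyloxy)phenyl]-2,3-dihydro-1-benzofuran-3-carboxylate F4. Preparative chromatography on a chiral stationary phase separates the enantiomers, and the (2S,3R) fraction comes back to the route at 6.

3. Step 2. A 1,2-hydride shift may compete and give the β-keto ester, or the acid may cleave the electron-rich benzylic aryl ether. The fallback is an acid-free homologation and sets out from 3. Decarboxylative trichloromethylation (CCl3CO2Na, CCl3CO2H, DMF, rt) gives racemic 1-[4-(benzyloxy)-2-{[3,4,5-tris(benzyloxy)phenyl]methoxy}phenyl]-2,2,2-trichloroethanol F5. Jocic-type reductive homologation (NaBH4, NaOH, t-BuOH, 55 °C) gives 2-[4-(benzyloxy)-2-{[3,4,5-tris(benzyloxy)phenyl]methoxy}phenyl]acetic acid F6. Esterification (EtI, K2CO3, DMF) gives ethyl 2-[4-(benzyloxy)-2-{[3,4,5-tris(benzyloxy)phenyl]methoxy}phenyl]acetate F7. Regitz diazo transfer (p-ABSA, DBU, MeCN) then comes back to the route at 5.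

**Further compounds**

F1 | step 9 | (2R,3R)-dihydrorobinetin | Oc1ccc2c(c1)O[C@H](c1cc(O)c(O)c(O)c1)[C@@H](O)C2=O
F2 | step 9 | (2R,3R)-7-(benzyloxy)-3-hydroxy-2-[3,4,5-tris(benzyloxy)phenyl]chroman-4-one | c1ccc(cc1)COc1ccc2c(c1)O[C@H](c1cc(OCc3ccccc3)c(OCc3ccccc3)c(OCc3ccccc3)c1)[C@@H](O)C2=O
F3 | step 9 | (2R,3S,4R)-7-(benzyloxy)-2-[3,4,5-tris(benzyloxy)phenyl]chromane-3,4-diol | c1ccc(cc1)COc1ccc2c(c1)O[C@H](c1cc(OCc3ccccc3)c(OCc3ccccc3)c(OCc3ccccc3)c1)[C@@H](O)[C@@H]2O
F4 | step 4 | racemic cis ethyl 6-(benzyloxy)-2-[3,4,5-tris(benzyloxy)phenyl]-2,3-dihydro-1-benzofuran-3-carboxylate (both enantiomers) | c1ccc(cc1)COc1ccc2c(c1)O[C@H](c1cc(OCc3ccccc3)c(OCc3ccccc3)c(OCc3ccccc3)c1)[C@@H]2C(=O)OCC.c1ccc(cc1)COc1ccc2c(c1)O[C@@H](c1cc(OCc3ccccc3)c(OCc3ccccc3)c(OCc3ccccc3)c1)[C@H]2C(=O)OCC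
F5 | step 2 | racemic 1-[4-(benzyloxy)-2-{[3,4,5-tris(benzyloxy)phenyl]methoxy}phenyl]-2,2,2-trichloroethanol | OC(c1ccc(OCc2ccccc2)cc1OCc1cc(OCc2ccccc2)c(OCc2ccccc2)c(OCc2ccccc2)c1)C(Cl)(Cl)Cl
F6 | step 2 | 2-[4-(benzyloxy)-2-{[3,4,5-tris(benzyloxy)phenyl]methoxy}phenyl]acetic acid | OC(=O)Cc1ccc(OCc2ccccc2)cc1OCc1cc(OCc2ccccc2)c(OCc2ccccc2)c(OCc2ccccc2)c1
F7 | step 2 | ethyl 2-[4-(benzyloxy)-2-{[3,4,5-tris(benzyloxy)phenyl]methoxy}phenyl]acetate | CCOC(=O)Cc1ccc(OCc2ccccc2)cc1OCc1cc(OCc2ccccc2)c(OCc2ccccc2)c(OCc2ccccc2)c1
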